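Two questions stand on elm: does the excess of right-handed over left-handed substrate reach the level, and how high does it climb?

all flasks: left-handed substrate 0.20 M; right-handed substrate 0.20 M

| flask | partner | precatalyst | remark | time |
|---|---|---|---|---|
| elm | 0.20 M | 0.36 mM | the very flask that is asked about, followed so far |  |
| ash | 0.20 M | 0.54 mM | run made earlier |  |
| flask | 0.200 M | 0.36 mM |  | 1.5 h |

| run | time / min | right-handed substrate / % | left-handed substrate / % | left-handed product / % |
|---|---|---|---|---|
| elm | 5.00 | 51 | 49 | 2 |
| elm | 10.0 | 51 | 51 | 3 |
| elm | 15.0 | 46 | 50 | 2 |
| elm | 20.0 | 50 | 46 | 6 |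
| elm | 25.0 | 49 | 44 | 5 |
| elm | 30.0 | 47 | 43 | 5 |
| elm | 40.0 | 46 | 38 | 10 |
| ash | 8.00 | 51 | 49 | 0 |
| ash | 12.0 | 47 | 48 | 1 |
| ash | 15.0 | 49 | 46 | 1 |
| ash | 25.0 | 47 | 42 | 8 |
| ash | 40.0 | 46 | 38 | 11 |
| ash | 60.0 | 44 | 30 | 16 |
| ash | 90.0 | 45 | 24 | 24 |

(scatter of a reading: 1.5 percentage points)

* whether the excess of right-handed substrate over left-handed substrate among what is left of the two reaches 95% by 1.5 h (no / yes)
* the highest excess of right-handed substrate over left-handed substrate among what is left of the two up to 1.5 h

- free catalyst is single-handed; left-handed substrate and right-handed substrate are mirror images of each other, charged as a racemate, each of them at the stated concentration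
- the numbers in the tables scatter by 1.5 percentage points (one standard deviation)

I count lifetimes: for a substrate, x = ln(charge / what is left), each substrate being charged at half of the total. In ash I sum the counts of the last 3 readings, to soften the scatter of 1.5 percentage points, and the left-handed sum over the right-handed sum is 4.80. This ratio of the two counts is the selectivity factor s, a reading that I take as constant.

As far as its scattered readings show, the excess curve of elm starts flat: at 15.0 min the left-handed substrate still reads 50%. Past that knee it climbs, and at 40.0 min the left-handed count is 0.274. To reach 1.5 h I add the gain ash made from 40.0 min to 90.0 min, 0.460, scaled by my own assumption with the precatalyst ratio 0.667, which brings my estimate for elm to 0.581.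

Then s gives 28.0% left-handed and 44.3% right-handed substrate, so an excess of 22.6%. The loss, 27.7% of the total, is less than the partner charge of 50.0% on that scale, if each substrate lost takes one partner. So by my reckoning the partner does not stop the curve in elm before 1.5 h, and I put the top at that end.

The level asks for a left-handed count of ln((1 + excess)/(1 − excess))/(1 − 1/s) = 4.63, far above my estimate of 0.581 for elm, so I answer no.

The forecast also says no but puts the top at 31%, higher than my 22.6%, holding that “The rate therefore appears capped, not proportional to loading”.

Elm gives no and a top of 20.2%, standing at 1.50 h with 29.4% left-handed and 44.3% right-handed substrate, and 47% of the partner still there.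

    free catalyst + left-handed substrate ⇌ catalyst intermediate A (K = 4.90 M⁻¹, k = 2000 M⁻¹ min⁻¹)
    free catalyst + right-handed substrate ⇌ catalyst intermediate B (K = 3.30 M⁻¹, k = 3300 M⁻¹ min⁻¹)
    partner + catalyst intermediate A → free catalyst + left-handed product (k = 130 M⁻¹ min⁻¹)
    partner + catalyst intermediate B → free catalyst + right-handed product (k = 42.0 M⁻¹ min⁻¹)
    left-handed product ⇌ right-handed product (k = 0.00360 min⁻¹)
    partner + precatalyst → free catalyst + spent reagent (k = 0.160 M⁻¹ min⁻¹)
    2 free catalyst → spent catalyst (k = 160 M⁻¹ min⁻¹)

From that left-handed amount, s gives 44.8% right-handed substrate and an excess of 20.8%. In a neighbour flask with 0.80 M of partner, the left-handed substrate ends at 3.23%, a count of 2.74, below the 4.63 the level asks. There s gives 28.3% right-handed substrate and an excess of 79.5%; the computed top is 77.1%.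

Readings and results were generated by integration on assumed constants, and the scatter is random.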